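The oxazaborolidine–AlBr3 catalyst is made from the diarylprolinol enantiomer that furnishes the (6R) photoadduct; the observed sense settles the choice.

## Retrosynthetic overview

1. Target 21 ⇒ keto alcohol 19 + linoleic acid 20, joined last by a lipase-catalysed esterification.
2. 19 ⇒ trans keto acetal 14: the C=CH2 comes from the cyclobutyl ketone (Wittig), the methyl ketone from the masked aldehyde (MeMgBr, oxidation).
3. 14 ⇒ cyclohexene 10: terminus-differentiating ozonolysis of C2=C3, then cis→trans epimerisation α to the new ketone.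
4. 10 ⇒ enol triflate 6 + allyl silyl ether 8 (hydroboration/B-alkyl Suzuki); 6 ⇒ bicyclic ketone 4.
5. 4 ⇒ cyclohexenone 1 + isobutene 2: the cyclobutane (the only ring of the target) is formed first by a catalytic enantioselective [2+2] photocycloaddition; the six-membered ring is a scaffold that is opened in step 5.

## Route

Step 1
Reactants: 1 cyclohex-2-en-1-one; 2 2-methylpropene (isobutene)
Product: 4 (1R,6R)-7,7-dimethylbicyclo[4.2.0]octan-2-one (cis-fused), via trans-fused (1S,6R)-ketone 3 (not isolated)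
Conditions: 2 (10 equiv), diarylprolinol-derived B-aryl oxazaborolidine·AlBr3 (50 mol%, the one enantiomer that gives 3), CH2Cl2, −75 °C, hν 366 nm; then basic Al2O3, CH2Cl2, rt
Reagents that add atoms: none
Why: Chiral-Lewis-acid-catalysed enantioselective enone–alkene [2+2] photocycloaddition, in which only the catalyst-bound enone absorbs at 366 nm and one face of its β-carbon is shielded, so the head-to-tail adduct forms with C6 set as R, and the epimerisable C1 is then equilibrated on alumina to the cis ring fusion.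

Step 2
Reactants: 4 (1R,6R)-7,7-dimethylbicyclo[4.2.0]octan-2-one
Product: 6 (1R,6R)-7,7-dimethylbicyclo[4.2.0]oct-2-en-2-yl trifluoromethanesulfonate, via lithium enolate 5 (not isolated)
Conditions: LDA (1.1 equiv), THF, −78 °C; PhNTf2, −78 → 0 °C; aqueous work-up
Reagents that add atoms: N-phenylbis(trifluoromethanesulfonimide), O=S(=O)(N(c1ccccc1)S(=O)(=O)C(F)(F)F)C(F)(F)F
Why: Kinetic enolisation takes the C3 methylene proton rather than the strained cyclobutane methine, and O-sulfonylation of the enolate (enol triflate synthesis) fixes the C2=C3 double bond without touching C1 or C6.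

Step 3
Reactants: 7 prop-2-en-1-ol (allyl alcohol)
Product: 8 (allyloxy)(tert-butyl)diphenylsilane
Conditions: TBDPSCl, imidazole, CH2Cl2, 0 °C → rt
Reagents that add atoms: tert-butyl(chloro)diphenylsilane, CC(C)(C)[Si](Cl)(c1ccccc1)c1ccccc1
Why: Imidazole-promoted silylation of a primary alcohol gives an ether that survives ozone, catalytic acid, alkoxide, ylide and Grignard reagent.

Step 4
Reactants: 6 enol triflate; 8 (allyloxy)(tert-butyl)diphenylsilane
Product: 10 tert-butyl{3-[(1R,6R)-7,7-dimethylbicyclo[4.2.0]oct-2-en-2-yl]propoxy}diphenylsilane, via B-alkyl-9-BBN 9 (not isolated)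
Conditions: 8, 9-BBN-H, THF, 0 °C → rt; then 6, Pd(dppf)Cl2 (5 mol%), aq. K3PO4, DMF, 50 °C
Reagents that add atoms: none
Why: Anti-Markovnikov hydroboration followed by B-alkyl Suzuki–Miyaura coupling joins the three-carbon silyloxy chain to C2 regiospecifically, and the ring stereocentres are not involved.

Step 5
Reactants: 10 cyclohexene
Product: 13 4-[(tert-butyldiphenylsilyl)oxy]-1-[(1R,2R)-2-(3,3-dimethoxypropyl)-3,3-dimethylcyclobutyl]butan-1-one (cis), via methoxy-hydroperoxide aldehyde 11 (not isolated), via methoxy-hydroperoxide acetal 12 (not isolated)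
Conditions: O3, CH2Cl2/MeOH 5:1, −78 °C; TsOH·H2O (10 mol%), rt; NaHCO3, then Me2S, rt
Reagents that add atoms: ozone, [O-][O+]=O; methanol, CO
Why: Criegee ozonolysis with in-situ terminus differentiation: the more substituted carbon (C2) leaves as the carbonyl oxide and is trapped by methanol, the free aldehyde at C3 becomes the dimethyl acetal under acid, and Me2S then unveils the ketone, so no free 1,6-keto aldehyde that could undergo aldol cyclisation is present.

Step 6
Reactants: 13 cis keto acetal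
Product: 14 4-[(tert-butyldiphenylsilyl)oxy]-1-[(1S,2R)-2-(3,3-dimethoxypropyl)-3,3-dimethylcyclobutyl]butan-1-one (trans)
Conditions: NaOMe (0.2 equiv), MeOH, rt, to equilibrium; chromatography, minor cis isomer recycled
Reagents that add atoms: none
Why: Base-catalysed epimerisation through the enolate moves the acyl group to the thermodynamically preferred trans position relative to the fixed (R) centre next to the gem-dimethyl group, which sets the second ring stereocentre as S.

Step 7
Reactants: 14 trans keto acetal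
Product: 15 tert-butyl({4-[(1S,2R)-2-(3,3-dimethoxypropyl)-3,3-dimethylcyclobutyl]pent-4-en-1-yl}oxy)diphenylsilane
Conditions: Ph3PCH3Br, KOtBu, THF, 0 °C → 45 °C
Reagents that add atoms: methyltriphenylphosphonium bromide, C[P+](c1ccccc1)(c1ccccc1)c1ccccc1.[Br-]
Why: Wittig methylenation converts the ketone into the 1,1-disubstituted alkene, and any enolisation under the basic conditions returns the already favoured trans isomer.

Step 8
Reactants: 15 alkene acetal
Product: 16 3-[(1R,4S)-4-{5-[(tert-butyldiphenylsilyl)oxy]pent-1-en-2-yl}-2,2-dimethylcyclobutyl]propanal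
Conditions: PPTS (0.2 equiv), acetone/H2O 10:1, 50 °C
Reagents that add atoms: water, O
Why: Mild acid-catalysed acetal hydrolysis frees the aldehyde while the TBDPS ether and the 1,1-disubstituted alkene are inert to PPTS.

Step 9
Reactants: 16 aldehyde
Product: 17 4-[(1R,4S)-4-{5-[(tert-butyldiphenylsilyl)oxy]pent-1-en-2-yl}-2,2-dimethylcyclobutyl]butan-2-ol (both carbinol epimers)
Conditions: MeMgBr, THF, −78 → 0 °C; sat. aq. NH4Cl
Reagents that add atoms: methylmagnesium bromide, C[Mg]Br
Why: Grignard addition to the only carbonyl group present installs the methyl carbon, and the uncontrolled carbinol centre is removed in the next step.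

Step 10
Reactants: 17 secondary alcohol
Product: 18 4-[(1R,4S)-4-{5-[(tert-butyldiphenylsilyl)oxy]pent-1-en-2-yl}-2,2-dimethylcyclobutyl]butan-2-one
Conditions: Dess–Martin periodinane, CH2Cl2, 0 °C → rt
Reagents that add atoms: none
Why: Dess–Martin oxidation gives the methyl ketone under neutral conditions that leave the alkene, the silyl ether and both ring stereocentres (neither is α to a carbonyl now) untouched.

Step 11
Reactants: 18 silyl ether
Product: 19 4-[(1R,4S)-4-(5-hydroxypent-1-en-2-yl)-2,2-dimethylcyclobutyl]butan-2-one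
Conditions: TBAF, AcOH (1:1), THF, 0 °C → rt
Reagents that add atoms: none
Why: Fluoride-mediated Si–O cleavage frees the primary alcohol, and the acetic acid buffer prevents base-induced aldol chemistry of the methyl ketone.

Step 12
Reactants: 19 keto alcohol; 20 (9Z,12Z)-octadeca-9,12-dienoic acid (linoleic acid, 1.2 equiv)
Product: 21 4-[(1S,2R)-3,3-dimethyl-2-(3-oxobutyl)cyclobutyl]pent-4-en-1-yl (9Z,12Z)-octadeca-9,12-dienoate (target)
Conditions: immobilised Candida antarctica lipase B (a lipase), 4 Å MS, n-heptane, 45 °C, Ar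
Reagents that add atoms: none
Why: Lipase-catalysed esterification, in which the serine acyl-enzyme formed from the fatty acid is passed to the unhindered primary alcohol at neutral pH, so the skipped (Z,Z)-diene, the exocyclic alkene and the ketone are not isomerised or attacked, and the sieves drive the equilibrium by removing water.

## Compound list

1 | cyclohex-2-en-1-one | O=C1C=CCCC1 | starting material
2 | 2-methylpropene (isobutene) | CC(C)=C | starting material
3 | (1S,6R)-7,7-dimethylbicyclo[4.2.0]octan-2-one (trans-fused) | O=C1CCC[C@@H]2[C@@H]1CC2(C)C | intermediate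
4 | (1R,6R)-7,7-dimethylbicyclo[4.2.0]octan-2-one (cis-fused) | O=C1CCC[C@@H]2[C@H]1CC2(C)C | intermediate
5 | lithium (1R,6R)-7,7-dimethylbicyclo[4.2.0]oct-2-en-2-olate | [Li]OC1=CCC[C@@H]2[C@H]1CC2(C)C | intermediate
6 | (1R,6R)-7,7-dimethylbicyclo[4.2.0]oct-2-en-2-yl trifluoromethanesulfonate | O=S(=O)(OC1=CCC[C@@H]2[C@H]1CC2(C)C)C(F)(F)F | intermediate
7 | prop-2-en-1-ol (allyl alcohol) | C=CCO | starting material
8 | (allyloxy)(tert-butyl)diphenylsilane | C=CCO[Si](c1ccccc1)(c1ccccc1)C(C)(C)C | intermediate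
9 | 9-{3-[(tert-butyldiphenylsilyl)oxy]propyl}-9-borabicyclo[3.3.1]nonane | CC(C)(C)[Si](OCCCB1C2CCCC1CCC2)(c1ccccc1)c1ccccc1 | intermediate
10 | tert-butyl{3-[(1R,6R)-7,7-dimethylbicyclo[4.2.0]oct-2-en-2-yl]propoxy}diphenylsilane | CC(C)(C)[Si](OCCCC1=CCC[C@@H]2[C@H]1CC2(C)C)(c1ccccc1)c1ccccc1 | intermediate
11 | 3-[(1R,4R)-4-{4-[(tert-butyldiphenylsilyl)oxy]-1-hydroperoxy-1-methoxybutyl}-2,2-dimethylcyclobutyl]propanal (epimers at the peroxy carbon) | O=CCC[C@@H]1[C@H](C(OC)(OO)CCCO[Si](c2ccccc2)(c2ccccc2)C(C)(C)C)CC1(C)C | intermediate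
12 | tert-butyl{4-[(1R,2R)-2-(3,3-dimethoxypropyl)-3,3-dimethylcyclobutyl]-4-hydroperoxy-4-methoxybutoxy}diphenylsilane (epimers at the peroxy carbon) | COC(OC)CC[C@@H]1[C@H](C(OC)(OO)CCCO[Si](c2ccccc2)(c2ccccc2)C(C)(C)C)CC1(C)C | intermediate
13 | 4-[(tert-butyldiphenylsilyl)oxy]-1-[(1R,2R)-2-(3,3-dimethoxypropyl)-3,3-dimethylcyclobutyl]butan-1-one (cis) | COC(OC)CC[C@@H]1[C@H](C(=O)CCCO[Si](c2ccccc2)(c2ccccc2)C(C)(C)C)CC1(C)C | intermediate
14 | 4-[(tert-butyldiphenylsilyl)oxy]-1-[(1S,2R)-2-(3,3-dimethoxypropyl)-3,3-dimethylcyclobutyl]butan-1-one (trans) | COC(OC)CC[C@@H]1[C@@H](C(=O)CCCO[Si](c2ccccc2)(c2ccccc2)C(C)(C)C)CC1(C)C | intermediate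
15 | tert-butyl({4-[(1S,2R)-2-(3,3-dimethoxypropyl)-3,3-dimethylcyclobutyl]pent-4-en-1-yl}oxy)diphenylsilane | COC(OC)CC[C@@H]1[C@@H](C(=C)CCCO[Si](c2ccccc2)(c2ccccc2)C(C)(C)C)CC1(C)C | intermediate
16 | 3-[(1R,4S)-4-{5-[(tert-butyldiphenylsilyl)oxy]pent-1-en-2-yl}-2,2-dimethylcyclobutyl]propanal | O=CCC[C@@H]1[C@@H](C(=C)CCCO[Si](c2ccccc2)(c2ccccc2)C(C)(C)C)CC1(C)C | intermediate
17 | 4-[(1R,4S)-4-{5-[(tert-butyldiphenylsilyl)oxy]pent-1-en-2-yl}-2,2-dimethylcyclobutyl]butan-2-ol (both carbinol epimers) | CC(O)CC[C@@H]1[C@@H](C(=C)CCCO[Si](c2ccccc2)(c2ccccc2)C(C)(C)C)CC1(C)C | intermediate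
18 | 4-[(1R,4S)-4-{5-[(tert-butyldiphenylsilyl)oxy]pent-1-en-2-yl}-2,2-dimethylcyclobutyl]butan-2-one | CC(=O)CC[C@@H]1[C@@H](C(=C)CCCO[Si](c2ccccc2)(c2ccccc2)C(C)(C)C)CC1(C)C | intermediate
19 | 4-[(1R,4S)-4-(5-hydroxypent-1-en-2-yl)-2,2-dimethylcyclobutyl]butan-2-one | CC(=O)CC[C@@H]1[C@@H](C(=C)CCCO)CC1(C)C | intermediate
20 | (9Z,12Z)-octadeca-9,12-dienoic acid (linoleic acid) | CCCCC/C=C\C/C=C\CCCCCCCC(=O)O | starting material
21 | 4-[(1S,2R)-3,3-dimethyl-2-(3-oxobutyl)cyclobutyl]pent-4-en-1-yl (9Z,12Z)-octadeca-9,12-dienoate (IN0146) | C=C(CCCOC(=O)CCCCCCC/C=C\C/C=C\CCCCC)[C@H]1CC(C)(C)[C@@H]1CCC(C)=O | target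

## Step count and risks

Total steps: 12. Longest linear sequence: 11 steps (steps 1, 2, 4–12, from cyclohexenone 1); step 3 is a one-step side branch.

The three steps most likely to fail:

**Step 1 (enantioselective photocycloaddition).** The risks are modest ee, high catalyst loading and head-to-head regioisomers on scale. The fallback sets out from 1 (with 2) and comes back at 4. Uncatalysed irradiation of 1 with 2 (hν 350 nm, CH2Cl2, −70 °C, then basic alumina) gives 4 as a racemate together with its enantiomer (1S,6S)-7,7-dimethylbicyclo[4.2.0]octan-2-one F1. A ketoreductase (alcohol dehydrogenase, NADPH recycled with isopropanol, buffer, 30 °C) then reduces both enantiomers from the same carbonyl face. This gives the diastereomeric alcohols (1R,2S,6R)-7,7-dimethylbicyclo[4.2.0]octan-2-ol F2 and (1S,2S,6S)-7,7-dimethylbicyclo[4.2.0]octan-2-ol F3, which are separated on silica. Dess–Martin oxidation of F2 returns enantiopure 4.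

**Step 5 (one-pot ozonolysis with terminus differentiation).** The risks are the wrong Criegee regiochemistry, partial ketalisation of the ketone and loss of the silyl ether. The fallback sets out from 10 and comes back at 17, replacing the protecting-group differentiation by a chemoselective carbonyl addition. Plain ozonolysis of 10 (O3, CH2Cl2, −78 °C, then PPh3) gives the cis keto aldehyde 4-[(tert-butyldiphenylsilyl)oxy]-1-[(1R,2R)-3,3-dimethyl-2-(3-oxopropyl)cyclobutyl]butan-1-one F4, which is used at once. MeTi(OiPr)3 (THF, −40 → 0 °C) adds only to the aldehyde and gives the cis hydroxy ketone 4-[(tert-butyldiphenylsilyl)oxy]-1-[(1R,2R)-2-(3-hydroxybutyl)-3,3-dimethylcyclobutyl]butan-1-one F5. NaOMe in MeOH equilibrates it to the trans hydroxy ketone 4-[(tert-butyldiphenylsilyl)oxy]-1-[(1S,2R)-2-(3-hydroxybutyl)-3,3-dimethylcyclobutyl]butan-1-one F6. Excess Ph3P=CH2 (3.5 equiv, THF) then methylenates the ketone in the presence of the free hydroxyl and delivers 17.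

**Step 7 (methylenation of an α-branched, enolisable ketone).** The risks are slow olefination, enolisation and loss of trans purity. The fallback sets out from 14 and comes back at 15 by a two-step Peterson olefination. Me3SiCH2Li with anhydrous CeCl3 (THF, −78 °C) adds to the ketone without enolising it and gives the β-hydroxysilane tert-butyl{4-[(1S,2R)-2-(3,3-dimethoxypropyl)-3,3-dimethylcyclobutyl]-4-hydroxy-5-(trimethylsilyl)pentoxy}diphenylsilane F7. KH in THF (0 °C → rt) then causes syn-elimination to 15, and the acetal and silyl ether are stable to this base.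

## Further compounds

F1 | step 1 | (1S,6S)-7,7-dimethylbicyclo[4.2.0]octan-2-one | O=C1CCC[C@H]2[C@@H]1CC2(C)C
F2 | step 1 | (1R,2S,6R)-7,7-dimethylbicyclo[4.2.0]octan-2-ol | O[C@H]1CCC[C@@H]2[C@H]1CC2(C)C
F3 | step 1 | (1S,2S,6S)-7,7-dimethylbicyclo[4.2.0]octan-2-ol | O[C@H]1CCC[C@H]2[C@@H]1CC2(C)C
F4 | step 5 | 4-[(tert-butyldiphenylsilyl)oxy]-1-[(1R,2R)-3,3-dimethyl-2-(3-oxopropyl)cyclobutyl]butan-1-one | O=CCC[C@@H]1[C@H](C(=O)CCCO[Si](c2ccccc2)(c2ccccc2)C(C)(C)C)CC1(C)C
F5 | step 5 | 4-[(tert-butyldiphenylsilyl)oxy]-1-[(1R,2R)-2-(3-hydroxybutyl)-3,3-dimethylcyclobutyl]butan-1-one (both carbinol epimers) | CC(O)CC[C@@H]1[C@H](C(=O)CCCO[Si](c2ccccc2)(c2ccccc2)C(C)(C)C)CC1(C)C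
F6 | step 5 | 4-[(tert-butyldiphenylsilyl)oxy]-1-[(1S,2R)-2-(3-hydroxybutyl)-3,3-dimethylcyclobutyl]butan-1-one (both carbinol epimers) | CC(O)CC[C@@H]1[C@@H](C(=O)CCCO[Si](c2ccccc2)(c2ccccc2)C(C)(C)C)CC1(C)C
F7 | step 7 | tert-butyl{4-[(1S,2R)-2-(3,3-dimethoxypropyl)-3,3-dimethylcyclobutyl]-4-hydroxy-5-(trimethylsilyl)pentoxy}diphenylsilane (both carbinol epimers) | COC(OC)CC[C@@H]1[C@@H](C(O)(C[Si](C)(C)C)CCCO[Si](c2ccccc2)(c2ccccc2)C(C)(C)C)CC1(C)C
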